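**Plan**
- Skeleton numbers are those of the target: ten-membered ring C1–C10 (C14 = ester carbon on C10, C15 = methyl on C4), lactone C6–O–C12(=O)–C11(=C13)–C7, ester on O8, hydroxyl on O9. α is the face of ring C5–C10 that carries O6, β the opposite face.
- The ten-membered ring holds the 1,5-diene C10=C1–C2–C3–C4=C5. A retro-[3,3] shift cuts its central σ-bond C2–C3 and gives cyclohexane C5–C10 (19) with a 10-vinyl (C1=C2) and a 5-isopropenyl (C4=C3) group; the C5–C10 bond is a temporary ring bond.
- Further cuts, in order: C4=C3 (ketone methylenation), O6–C12 (lactonisation), C8–O (epoxide opening), C7–C11 (allyl–alkenyl coupling), C1=C2 (selenoxide elimination), then C5–C6 and C9–C10 (Diels–Alder of diene 3 with alkylidene lactone 6).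
- Forward: the cyclohexene C5–C10 arises first (step 3), the γ-lactone second (step 11), and in step 13 the six-membered ring is exchanged for the ten-membered ring.
- Stereochemistry: C5, C6, C9 and C10 from one endo Diels–Alder under a chiral oxazaborolidinium catalyst; C7 by inversion in the Stille coupling; C8 and C9 by hydroxyl-directed epoxidation and anti opening; both ring alkene geometries from the chair Cope transition state of the lactone-locked cyclohexane.

Key step: step 13

Assumption: the (S)-oxazaborolidinium catalyst of step 3 is taken to deliver diene 3 to the face of 6 that gives 7 as drawn; if the opposite sense is found, the (R)-catalyst is used.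

Step 1
Reactants: 1 (1E,3E)-buta-1,3-diene-1,4-diyl diacetate
Product: 3 (1E,3E)-4-(tert-butyldimethylsilyloxy)buta-1,3-dien-1-yl acetate, via lithium dienolate 2 (not isolated)
Conditions: MeLi (2.0 equiv), THF, −78 °C; then TBSCl, HMPA, −78 °C to 0 °C
Reagents that add atoms: tert-butyldimethylsilyl chloride, C[Si](C)(Cl)C(C)(C)C
Why: Methyllithium cleaves one enol acetate to the lithium dienolate with retention of the E,E geometry (the anionic mono-enolate is slower to react again), and the silyl chloride traps it on oxygen (enolate generation from an enol ester, O-silylation).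

Step 2
Reactants: 4 3-(triphenyl-λ5-phosphanylidene)oxolan-2-one; 5 methylglyoxal (2-oxopropanal, 40% in water)
Product: 6 (E)-3-(2-oxopropylidene)oxolan-2-one
Conditions: CH2Cl2/H2O, 0 °C to rt
Reagents that add atoms: none
Why: The stabilised ylide reacts only at the aldehyde carbonyl and gives the E-alkylidene lactone, acetyl trans to the lactone carbonyl (Wittig reaction).

Step 3
Reactants: 3 (1E,3E)-4-(tert-butyldimethylsilyloxy)buta-1,3-dien-1-yl acetate; 6 (E)-3-(2-oxopropylidene)oxolan-2-one
Product: 7 spirolactone cycloadduct (cyclohex-7-ene C5–C10; 5α-acetyl; 6α-OTBS; 9α-OAc; C10 spiro)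
Conditions: (S)-1-(2-methylphenyl)-3,3-diphenyltetrahydro-1H,3H-pyrrolo[1,2-c][1,3,2]oxazaborole protonated with HN(SO2CF3)2 (20 mol%), CH2Cl2, −40 °C to −20 °C
Reagents that add atoms: none
Why: The catalyst binds the ketone (only it has the α-C–H for two-point binding), so C10 is the electrophilic terminus and bonds to the acetoxy-bearing diene carbon while the siloxy carbon bonds to C5; endo approach of the acetyl group places Ac, OTBS, OAc and C1 on the α face, and the catalyst sets the absolute sense at C5, C6, C9 and C10 (enantioselective Lewis-acid-catalysed Diels–Alder reaction).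

Step 4
Reactants: 7 spirolactone cycloadduct
Product: 9 selenide methyl ester (10α-CH2CH2SePh; 10β-CO2Me), via sodium carboxylate 8 (not isolated)
Conditions: PhSeNa (from PhSeH and NaH), THF–HMPA, 60 °C; then MeI, 0 °C to rt
Reagents that add atoms: sodium benzeneselenolate, [Na+].[Se-]c1ccccc1; iodomethane, CI
Why: The soft selenolate opens the γ-lactone by SN2 attack at the primary O–CH2 carbon (C2), faster than attack at the hindered secondary acetate, and the freed carboxylate is methylated in the same flask (lactone alkyl–oxygen cleavage, carboxylate alkylation).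

Step 5
Reactants: 9 selenide methyl ester
Product: 11 10α-vinyl ester (5α-acetyl; 6α-OTBS; 9α-OAc; C7=C8), via selenoxide 10 (not isolated)
Conditions: H2O2 (30%), pyridine, CH2Cl2, 0 °C, then 40 °C
Reagents that add atoms: none
Why: Oxidation at selenium and syn-elimination of the primary selenoxide can only take a C1 hydrogen and gives the C1=C2 vinyl group; pyridine suppresses seleninic-acid side reactions (selenoxide elimination).

Step 6
Reactants: 12 methyl propiolate
Product: 13 methyl 2-(tributylstannyl)prop-2-enoate
Conditions: Bu3SnH, Pd(PPh3)4 (1 mol%, zerovalent palladium), THF, 0 °C to rt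
Reagents that add atoms: tributyltin hydride, CCCC[SnH](CCCC)CCCC
Why: Palladium-catalysed syn-hydrostannation of the ynoate places tin on the α-carbon (hydrostannation).

Step 7
Reactants: 11 10α-vinyl ester; 13 methyl 2-(tributylstannyl)prop-2-enoate
Product: 14 7β-(1-methoxycarbonylvinyl)cyclohex-8-ene (5α-acetyl; 6α-OTBS; 10α-vinyl; 10β-CO2Me)
Conditions: Pd2(dba)3 (5 mol%, zerovalent palladium), LiCl, DMF, 40 °C
Reagents that add atoms: none
Why: Palladium ionises the C9 acetate from the β face (anti) and the alkenyl group, transferred from tin, is reductively eliminated on that face at the unhindered terminus C7 (C9 is neopentyl), so net inversion gives the 7β-acrylate trans to O6 and moves the alkene to C8=C9 (Stille coupling of an allylic acetate).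

Step 8
Reactants: 14 7β-(1-methoxycarbonylvinyl)cyclohex-8-ene
Product: 15 6α-alcohol
Conditions: HF·pyridine, pyridine, THF, 0 °C to rt
Reagents that add atoms: none
Why: Buffered fluoride removes the silyl ether without base, so the β-hydroxy ketone is not cleaved and the trans hydroxy ester does not yet lactonise (desilylation).

Step 9
Reactants: 15 6α-alcohol
Product: 16 8α,9α-epoxide
Conditions: VO(acac)2 (5 mol%), t-BuOOH, CH2Cl2, 0 °C to rt
Reagents that add atoms: tert-butyl hydroperoxide, CC(C)(C)OO
Why: The homoallylic 6α-hydroxyl binds vanadium and delivers oxygen to the α face of C8=C9, while the electron-poor acrylate and the remote vinyl group are spared (hydroxyl-directed epoxidation).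

Step 10
Reactants: 16 8α,9α-epoxide
Product: 17 8β-methacrylate 9α-alcohol (6α-OH and acrylate ester still open)
Conditions: methacrylic acid (5 equiv), Cs2CO3 (0.3 equiv), BHT, DMF, 70 °C
Reagents that add atoms: methacrylic acid, C=C(C)C(=O)O
Why: Methacrylate attacks C8 by SN2 with inversion because C9 is neopentyl (next to quaternary C10), giving the 8β-ester and 9α-alcohol, and the non-acidic medium avoids participation of the neighbouring ester carbonyls (trans-diaxial epoxide opening by a carboxylate).

Step 11
Reactants: 17 8β-methacrylate 9α-alcohol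
Product: 18 trans-lactone methyl ketone (5α-acetyl)
Conditions: camphorsulfonic acid (10 mol%), benzene, 50 °C
Reagents that add atoms: none
Why: Acid-catalysed transesterification joins the 6α-hydroxyl and the 7β-acrylate ester into the trans-fused α-methylene-γ-lactone, and no other hydroxyl can reach C12 (lactonisation).

Step 12
Reactants: 18 trans-lactone methyl ketone
Product: 19 divinylcyclohexane (5α-isopropenyl; 10α-vinyl; 10β-CO2Me)
Conditions: Zn, CH2Br2, TiCl4 (reagent preformed at 0 °C), THF/CH2Cl2, 0 °C to rt
Reagents that add atoms: dibromomethane, BrCBr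
Why: The non-basic titanium–zinc methylene reagent converts the hindered, enolisable ketone into the isopropenyl group without epimerising C5 or eliminating the β-acyloxy group, and esters and lactone are inert (Lombardo methylenation).

Step 13
Reactants: 19 divinylcyclohexane
Product: 20 target germacranolide
Conditions: toluene (0.01 M, degassed), BHT, 110 °C, sealed tube
Reagents that add atoms: none
Why: Thermal [3,3]-sigmatropic (Cope) rearrangement of the 1,5-diene C2=C1–C10–C5–C4=C3 through a chair transition state: the C5–C10 σ-bond breaks while the vinyl terminus C2 bonds to the isopropenyl terminus C3. The closest known reaction type is the reversible elemane-to-germacrane Cope rearrangement of 1,2-dialkenylcyclohexanes, here in its conjugation-driven form. The ten-membered ring arises by ring expansion of cyclohexane C5–C10 (concerted suprafacial shift, no exo or endo attack), with the γ-lactone and both esters as spectators. No stereocentre is created (C5 and C10 become trigonal); the alkene geometries follow from the chair of the trans-lactone-locked cyclohexane, where the C10 vinyl is equatorial (C9 is pseudoaxial in the transition state and ends cis to C2, ester trans) and the C5 isopropenyl is axial (C6 is pseudoequatorial and ends trans to C3, 4E). The step needs the equilibrium on the ten-ring side: conjugation of C1=C10 with the C14 ester, two trisubstituted alkenes in place of a mono- and a 1,1-disubstituted one, and relief of the four axial groups of 19 (8-ester against CO2Me, 9-OH against isopropenyl) should provide the bias. C6, C7, C8 and C9 are untouched.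

**Compound list**
1 | (1E,3E)-buta-1,3-diene-1,4-diyl diacetate | CC(=O)O/C=C/C=C/OC(C)=O | starting material
2 | lithium (1E,3E)-4-acetoxybuta-1,3-dien-1-olate (not isolated) | [Li+].[O-]/C=C/C=C/OC(C)=O | intermediate
3 | (1E,3E)-4-(tert-butyldimethylsilyloxy)buta-1,3-dien-1-yl acetate | CC(=O)O/C=C/C=C/O[Si](C)(C)C(C)(C)C | intermediate
4 | 3-(triphenyl-λ5-phosphanylidene)oxolan-2-one | O=C1OCCC1=P(c1ccccc1)(c1ccccc1)c1ccccc1 | starting material
5 | methylglyoxal (2-oxopropanal) | CC(=O)C=O | starting material
6 | (E)-3-(2-oxopropylidene)oxolan-2-one | CC(=O)/C=C1\CCOC1=O | intermediate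
7 | spirolactone cycloadduct: cyclohex-7-ene C5–C10 with 5α-acetyl, 6α-OTBS, 9α-OAc, C10 spiro-fused to the γ-lactone C14(=O)–O–C2H2–C1H2 (C1 α, C14 β) | C1=C[C@H](O[Si](C)(C)C(C)(C)C)[C@H](C(C)=O)[C@]2(CCOC2=O)[C@@H]1OC(C)=O | intermediate
8 | sodium carboxylate of the opened lactone: 10α-(2-phenylselanylethyl), 10β-carboxylate (not isolated) | C1=C[C@H](O[Si](C)(C)C(C)(C)C)[C@H](C(C)=O)[C@@](CC[Se]c2ccccc2)(C(=O)[O-])[C@@H]1OC(C)=O.[Na+] | intermediate
9 | selenide methyl ester: 10α-(2-phenylselanylethyl), 10β-CO2Me, 5α-acetyl, 6α-OTBS, 9α-OAc, C7=C8 | C1=C[C@H](O[Si](C)(C)C(C)(C)C)[C@H](C(C)=O)[C@@](CC[Se]c2ccccc2)(C(=O)OC)[C@@H]1OC(C)=O | intermediate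
10 | selenoxide of 9 (not isolated) | C1=C[C@H](O[Si](C)(C)C(C)(C)C)[C@H](C(C)=O)[C@@](CC[Se](=O)c2ccccc2)(C(=O)OC)[C@@H]1OC(C)=O | intermediate
11 | 10α-vinyl ester: 10β-CO2Me, 5α-acetyl, 6α-OTBS, 9α-OAc, C7=C8 | C1=C[C@H](O[Si](C)(C)C(C)(C)C)[C@H](C(C)=O)[C@@](C=C)(C(=O)OC)[C@@H]1OC(C)=O | intermediate
12 | methyl propiolate | C#CC(=O)OC | starting material
13 | methyl 2-(tributylstannyl)prop-2-enoate | C=C(C(=O)OC)[Sn](CCCC)(CCCC)CCCC | intermediate
14 | cyclohex-8-ene with 7β-(1-methoxycarbonylvinyl), 6α-OTBS, 5α-acetyl, 10α-vinyl, 10β-CO2Me | C1=C[C@@H](C(=C)C(=O)OC)[C@H](O[Si](C)(C)C(C)(C)C)[C@H](C(C)=O)[C@@]1(C=C)C(=O)OC | intermediate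
15 | 6α-alcohol of 14 | C1=C[C@@H](C(=C)C(=O)OC)[C@H](O)[C@H](C(C)=O)[C@@]1(C=C)C(=O)OC | intermediate
16 | 8α,9α-epoxide of 15 | O1[C@@H]2[C@@H](C(=C)C(=O)OC)[C@H](O)[C@H](C(C)=O)[C@@](C=C)(C(=O)OC)[C@H]12 | intermediate
17 | 8β-methacryloyloxy-9α-hydroxy-6α-hydroxy cyclohexane with 7β-(1-methoxycarbonylvinyl), 5α-acetyl, 10α-vinyl, 10β-CO2Me | C=C(C)C(=O)O[C@H]1[C@@H](C(=C)C(=O)OC)[C@H](O)[C@H](C(C)=O)[C@@](C=C)(C(=O)OC)[C@@H]1O | intermediate
18 | trans-fused α-methylene-γ-lactone (O6–C12) with 5α-acetyl, 8β-methacrylate, 9α-OH, 10α-vinyl, 10β-CO2Me | C=C(C)C(=O)O[C@H]1[C@H]2C(=C)C(=O)O[C@@H]2[C@H](C(C)=O)[C@@](C=C)(C(=O)OC)[C@@H]1O | intermediate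
19 | divinylcyclohexane: as 18 with 5α-isopropenyl in place of acetyl | C=C(C)C(=O)O[C@H]1[C@H]2C(=C)C(=O)O[C@@H]2[C@H](C(C)=C)[C@@](C=C)(C(=O)OC)[C@@H]1O | intermediate
20 | target: (6R,7S,8S,9S)-germacra-1(10)E,4E,11(13)-trien-6,12-olide with 8-methacryloyloxy, 9-hydroxy and 14-oic acid methyl ester | C=C(C)C(=O)O[C@H]1[C@H]2C(=C)C(=O)O[C@@H]2/C=C(\C)CC/C=C(/C(=O)OC)[C@@H]1O | target

**Count**
Total steps: 13. Longest linear sequence: 11 steps (4 and 5 to 6, then 7, 9, 11, 14, 15, 16, 17, 18, 19, 20).

**Steps most likely to fail**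

Step 13. The [3,3] equilibrium may stay on the side of the cyclohexane, or the acrylate units may polymerise at the temperature needed. The fallback sets out from 19 and comes back at 20. The axial 9-hydroxyl of 19 is silylated (TBSOTf, 2,6-lutidine, CH2Cl2, 0 °C) to the 9-O-tert-butyldimethylsilyl ether of 19, F1. The bulky axial silyloxy group is syn-axial to the isopropenyl group, so the ground state of the cyclohexane is raised and the rearrangement is pushed further towards the ten-membered ring. Heating (toluene, BHT, 110–130 °C) gives the 9-O-silyl ether of the target, F2, and HF·pyridine then gives 20.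

Step 7. Ionisation of the neopentyl allylic acetate may be slow, and the π-allyl palladium intermediate may lose a β-hydrogen to a diene before the slow transfer from tin. The fallback sets out from 11 and comes back at 14. Methanolysis (K2CO3, MeOH, 0 °C) gives the 9α-allylic alcohol F3, and diethyl chlorophosphate with N-methylimidazole gives the allylic diethyl phosphate F4. Stannane 13 is transmetalated with CuCl (DMF, 0 °C, monovalent copper) to methyl 2-cuprioacrylate F5, which displaces the phosphate in anti-SN2' fashion at C7 and gives 14 with the same 7β configuration.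

Step 3. Facial or endo selectivity may be poor, or the strong Lewis acid may degrade the silyl dienol ether. The fallback sets out from 3 (with 6) and comes back at 7, using a covalently bound chiral controller and a thermal cycloaddition. Diene 3 is cleaved with MeLi (2 equiv, THF, −78 °C) to lithium (1E,3E)-4-(tert-butyldimethylsilyloxy)buta-1,3-dien-1-olate F6, which is acylated with (S)-2-methoxy-2-phenylacetyl chloride to the chiral dienyl ester F7. Cycloaddition with 6 (toluene, 80 °C) gives the mandelate analogue of 7, F8, as one of two separable diastereomers; the (R)-acid is used if the other face is favoured. Methanolysis of the activated α-alkoxy ester (K2CO3, MeOH, 0 °C) gives the 9α-alcohol F9, and Ac2O with DMAP and pyridine gives 7.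

**Further compounds**
F1 | step 13 | 9-O-tert-butyldimethylsilyl ether of 19 | C=C(C)C(=O)O[C@H]1[C@H]2C(=C)C(=O)O[C@@H]2[C@H](C(C)=C)[C@@](C=C)(C(=O)OC)[C@@H]1O[Si](C)(C)C(C)(C)C
F2 | step 13 | 9-O-tert-butyldimethylsilyl ether of 20 | C=C(C)C(=O)O[C@H]1[C@H]2C(=C)C(=O)O[C@@H]2/C=C(\C)CC/C=C(/C(=O)OC)[C@@H]1O[Si](C)(C)C(C)(C)C
F3 | step 7 | 9α-allylic alcohol from 11 | C1=C[C@H](O[Si](C)(C)C(C)(C)C)[C@H](C(C)=O)[C@@](C=C)(C(=O)OC)[C@@H]1O
F4 | step 7 | 9α-allylic diethyl phosphate | C1=C[C@H](O[Si](C)(C)C(C)(C)C)[C@H](C(C)=O)[C@@](C=C)(C(=O)OC)[C@@H]1OP(=O)(OCC)OCC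
F5 | step 7 | methyl 2-cuprioacrylate (not isolated) | C=C([Cu])C(=O)OC
F6 | step 3 | lithium (1E,3E)-4-(tert-butyldimethylsilyloxy)buta-1,3-dien-1-olate (not isolated) | [Li+].[O-]/C=C/C=C/O[Si](C)(C)C(C)(C)C
F7 | step 3 | (1E,3E)-4-(tert-butyldimethylsilyloxy)buta-1,3-dien-1-yl (S)-2-methoxy-2-phenylacetate | CO[C@H](C(=O)O/C=C/C=C/O[Si](C)(C)C(C)(C)C)c1ccccc1
F8 | step 3 | cycloadduct as 7 with 9α-(S)-2-methoxy-2-phenylacetoxy in place of 9α-acetoxy | C1=C[C@H](O[Si](C)(C)C(C)(C)C)[C@H](C(C)=O)[C@]2(CCOC2=O)[C@@H]1OC(=O)[C@@H](OC)c1ccccc1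
F9 | step 3 | 9α-alcohol of the spirolactone cycloadduct | C1=C[C@H](O[Si](C)(C)C(C)(C)C)[C@H](C(C)=O)[C@]2(CCOC2=O)[C@@H]1O
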